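**Plan**

- Retrosynthesis: the three angelate C–O bonds are cut first, then the 10,11-epoxide and the ring 3,4-epoxide, then the C6–C7 bond between ring and side chain, last C9=C10 (cross-metathesis) and C8–C9 (allylboration).
- Enabling feature: the C6–C7 bond lies between two oxygen-bearing carbons, ring C1 and chain C8, whose oxygens end as the same ester, and it is homoallylic to the ring C3–C4 unit. A diisopropylsilylene can therefore bridge O1 and O8, and the six-membered ring can enter as the cyclohexa-1,3-diene C3=C4–C5=C6 of toluene cis-dihydrodiol.
- Forward: bromo dienol 6 (C7–C11 and C14) is made in three steps and tied through silicon to O1 of the diol. The C6–C7 bond is closed by a palladium-catalysed reductive Heck cyclization onto the diene, which forms a temporary seven-membered silylene acetal ring; the carbocycle itself is bought.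
- Endgame: hydroxyl-directed epoxidation, desilylation, triple angeloylation and Shi epoxidation.
- Stereochemistry: C1 and C2 are bought with the diol; C6 is relayed from C1 by the tether; C3 and C4 are relayed from the C2 hydroxyl; C8 comes from Brown allylboration; C10 from the Shi ketone.

Key step: step 5

Remark on the chemistry: bisabolane numbering is used (ring C1–C6 with the chain on C6, esters on C1, C2 and C8, methyl on C3, chain C7(=C14H2)–C8–C9–C10–C11). The target is read as (1S,2S,3R,4R,6R,8S,10R), with the C6–C7 bond, O1, O2 and the ring epoxide oxygen all on one face of the ring. Natural toluene cis-dihydrodiol, (1S,2R), carries this C1/C2 configuration. 2-Bromoacrolein is made fresh because it does not keep.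

Step 1
Reactants: 1 acrolein
Product: 3 2-bromoacrolein, via 2,3-dibromopropanal 2 (not isolated)
Conditions: Br2, CH2Cl2, −78 °C; then Et3N, 0 °C
Reagents that add atoms: bromine, BrBr
Why: Bromine adds across the enal alkene and triethylamine removes the acidic α-hydrogen with loss of the β-bromide (bromination–dehydrobromination), the standard preparation of this enal.

Step 2
Reactants: 3 2-bromoacrolein
Product: 5 (S)-2-bromohexa-1,5-dien-3-ol, via diisopinocampheylborinate ester 4 (not isolated)
Conditions: allylMgBr, (−)-Ipc2BOMe, Et2O, −78 °C to rt; then 3, −78 °C; then NaOH, H2O2, 0 °C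
Reagents that add atoms: allylmagnesium bromide, C=CC[Mg]Br; (−)-B-methoxydiisopinocampheylborane, COB([C@@H]1C[C@@H]2C[C@H]([C@H]1C)C2(C)C)[C@@H]1C[C@@H]2C[C@H]([C@H]1C)C2(C)C (its boron and isopinocampheyl groups are held in 4 only)
Why: Brown allylboration through a chair six-membered transition state, in which the isopinocampheyl groups derived from (+)-α-pinene should deliver the allyl group to the Si face of the aldehyde and so set the future C8 as S by reagent control.

Step 3
Reactants: 5 (S)-2-bromohexa-1,5-dien-3-ol
Product: 6 (S)-2-bromo-6-methylhepta-1,5-dien-3-ol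
Conditions: RuCl2(=CHPh)(PCy3)(H2IMes) (second-generation Grubbs catalyst, 5 mol %), 2-methyl-2-butene (large excess), CH2Cl2, 40 °C
Reagents that add atoms: 2-methyl-2-butene, CC=C(C)C
Why: Olefin cross-metathesis turns the monosubstituted alkene into the prenyl group, while the electron-poor 2-bromo-1-alkene should stay out of the catalytic cycle and the carbinol centre is not touched.

Step 4
Reactants: 6 (S)-2-bromo-6-methylhepta-1,5-dien-3-ol; 7 (1S,2R)-3-methylcyclohexa-3,5-diene-1,2-diol (toluene cis-dihydrodiol)
Product: 9 silyl-tethered bromide (O1 of 7 and the oxygen of 6 bridged by diisopropylsilylene; O2–H free), via chlorosilyl ether 8 (not isolated)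
Conditions: iPr2SiCl2 (excess), imidazole, CH2Cl2, 0 °C; evaporation of excess silane; then 7 (1.5 equiv), imidazole, DMF, −20 to 0 °C
Reagents that add atoms: dichlorodiisopropylsilane, CC(C)[Si](Cl)(Cl)C(C)C
Why: Stepwise silylation (temporary silicon tether): the hindered alcohol 6 takes one chloride only, and the remaining Si–Cl should react at the less hindered O1 of the diol, remote from the C3 methyl group, as in the known selective silylation of arene cis-dihydrodiols at the distal hydroxyl; no stereocentre is formed.

Step 5
Reactants: 9 silyl-tethered bromide
Product: 10 cis-fused silylene acetal [(1S,2R,6R,8S): O1–Si(iPr)2–O8 bridge; C6–C7 bond cis to O1 and O2; C7=C14H2; C3=C4; C5H2; 2-OH free]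
Conditions: Pd(PPh3)4 (10 mol %), KOAc, Et3SiH (slow addition), DMF, 60 °C, 0.01 M
Reagents that add atoms: none
Why: Zerovalent palladium should insert into the C7–Br bond only, and the alkenylpalladium then adds syn across the diene terminus C6=C5 to leave an η3-allylpalladium over C5–C4–C3 whose ring β-hydrogens (on C6 and C2) are anti to the metal, so it waits until acetate passes hydride from Et3SiH to palladium and reductive elimination at the less substituted terminus C5 gives the trisubstituted C3=C4 alkene. The closest known reaction types are the reductive Heck cyclization with hydride capture of a π-allylpalladium formed from a 1,3-diene, the palladium-catalysed silane reduction of allyl esters (hydride to the less substituted allyl end) and ring closures through bis-alkoxysilane tethers. The one ring closed is the seven-membered 1,3-dioxa-2-silepane, by 7-exo-trig attack of C7 on C6. The one new stereocentre, C6, is controlled by the tether: the chain hangs from the C1 oxygen, so C7 can reach only the face of C6 that carries this oxygen (the trans-fused alternative would need the four-atom bridge to span the opposite face), which places the C6–C7 bond cis to O1 and O2. The step needs attack at C6 rather than C5 (tether length and formation of the allyl complex), hydride capture at C5 rather than at the tertiary, methyl-bearing C3, and ring closure faster than direct reduction of the alkenylpalladium, which high dilution and slow addition of the silane should secure.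

Step 6
Reactants: 10 cis-fused silylene acetal
Product: 11 epoxy silylene acetal (as 10, with a C3–C4 epoxide on the face of the C2 hydroxyl; configuration at C1, C2, C3, C4, C6 and C8 as in the target)
Conditions: VO(acac)2 (5 mol %), tBuOOH, CH2Cl2, 0 °C to rt
Reagents that add atoms: tert-butyl hydroperoxide, CC(C)(C)OO
Why: Hydroxyl-directed epoxidation: the vanadium alkoxide of the only free hydroxyl (allylic C2–OH) delivers oxygen to the same face of the trisubstituted C3=C4 alkene and so sets C3 and C4 cis to O2, while the C7=C14 and C10=C11 alkenes, which have no free allylic hydroxyl at this stage, should stay untouched.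

Step 7
Reactants: 11 epoxy silylene acetal
Product: 12 epoxy triol (1,2,8-trihydroxy-3,4-epoxybisabola-7(14),10-diene, configuration as in the target)
Conditions: Bu4NF, AcOH, THF, 0 °C to rt
Reagents that add atoms: none
Why: Fluoride-mediated desilylation cleaves both Si–O bonds, and the buffered medium should leave the epoxide alone because O2 is syn to the epoxide oxygen and cannot open it from the back (no Payne rearrangement).

Step 8
Reactants: 12 epoxy triol
Product: 13 tris-angelate (the 10,11-alkene precursor of the target)
Conditions: angelic acid, 2,4,6-trichlorobenzoyl chloride, Et3N, toluene, rt; then 12, 80 °C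
Reagents that add atoms: angelic acid, C/C=C(/C)C(=O)O
Why: Yamaguchi-type mixed anhydride esterification without a nucleophilic catalyst, in which the three hydroxyls attack the unhindered angeloyl carbonyl and the absence of DMAP should prevent Z to E isomerization to the tiglate; no stereocentre is touched.

Step 9
Reactants: 13 tris-angelate
Product: 14 target, (1S,2S,3R,4R,6R,8S,10R)-1,2,8-tris(angeloyloxy)-3,4:10,11-diepoxybisabol-7(14)-ene
Conditions: D-fructose-derived Shi ketone (30 mol %), KHSO5 (Oxone), K2CO3, Bu4NHSO4, MeCN–CH2(OMe)2–aqueous Na2B4O7 buffer, 0 °C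
Reagents that add atoms: potassium peroxymonosulfate, [K+].[O-]S(=O)(=O)OO
Why: Shi epoxidation, in which the chiral dioxirane should oxidize the electron-rich trisubstituted C10=C11 alkene through a spiro transition state ahead of the 1,1-disubstituted C7=C14 alkene and the electron-poor angelate alkenes, giving 10R by catalyst control.

**Compound list**

1 | acrolein | C=CC=O | starting material
2 | 2,3-dibromopropanal | O=CC(Br)CBr | intermediate (not isolated)
3 | 2-bromoacrolein | C=C(Br)C=O | intermediate
4 | (S)-2-bromohexa-1,5-dien-3-yl diisopinocampheylborinate | C=C(Br)[C@H](CC=C)OB([C@@H]1C[C@@H]2C[C@H]([C@H]1C)C2(C)C)[C@@H]1C[C@@H]2C[C@H]([C@H]1C)C2(C)C | intermediate (not isolated)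
5 | (S)-2-bromohexa-1,5-dien-3-ol | C=C(Br)[C@@H](O)CC=C | intermediate
6 | (S)-2-bromo-6-methylhepta-1,5-dien-3-ol | C=C(Br)[C@@H](O)CC=C(C)C | intermediate
7 | (1S,2R)-3-methylcyclohexa-3,5-diene-1,2-diol | CC1=CC=C[C@H](O)[C@@H]1O | starting material
8 | [(S)-2-bromo-6-methylhepta-1,5-dien-3-yloxy]chlorodiisopropylsilane | C=C(Br)[C@@H](O[Si](Cl)(C(C)C)C(C)C)CC=C(C)C | intermediate (not isolated)
9 | silyl-tethered bromide: diisopropylsilylene acetal of O1 of 7 and the hydroxyl of 6, O2–H free | CC1=CC=C[C@H](O[Si](C(C)C)(C(C)C)O[C@@H](CC=C(C)C)C(Br)=C)[C@@H]1O | intermediate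
10 | cis-fused silylene acetal (1S,2R,6R,8S), C6–C7 bond cis to O1 and O2 | C=C1[C@H](CC=C(C)C)O[Si](C(C)C)(C(C)C)O[C@H]2[C@@H]1CC=C(C)[C@H]2O | intermediate
11 | epoxy silylene acetal, ring epoxide cis to O2 | C=C1[C@H](CC=C(C)C)O[Si](C(C)C)(C(C)C)O[C@H]2[C@@H]1C[C@H]1O[C@@]1(C)[C@H]2O | intermediate
12 | epoxy triol | C=C([C@H](CC=C(C)C)O)[C@H]1C[C@H]2O[C@@]2(C)[C@@H](O)[C@H]1O | intermediate
13 | tris-angelate with 10,11-alkene | C=C([C@H](CC=C(C)C)OC(=O)/C(C)=C\C)[C@H]1C[C@H]2O[C@@]2(C)[C@@H](OC(=O)/C(C)=C\C)[C@H]1OC(=O)/C(C)=C\C | intermediate
14 | CNP0258231.4 | C=C([C@H](C[C@H]1OC1(C)C)OC(=O)/C(C)=C\C)[C@H]1C[C@H]2O[C@@]2(C)[C@@H](OC(=O)/C(C)=C\C)[C@H]1OC(=O)/C(C)=C\C | target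

**Count and risks**

Total steps: 9. Longest linear sequence: 9 (from acrolein; the diol 7 enters at step 4).

Steps most likely to fail:

1. Step 5. The alkenylpalladium may be reduced before the seven-membered ring closes, or hydride may be captured at C3 instead of C5, which would put the ring alkene at C4=C5. The fallback sets out from 9 and comes back to the route at 10. It cyclizes the same bromide by a radical chain instead (Bu3SnH added slowly, AIBN, benzene, 80 °C, high dilution). The tributyltin radical abstracts bromine, the alkenyl radical at C7 adds 7-exo to C6 on the face of the tether, and the allyl radical should take hydrogen at the less hindered C5. This fallback makes no new compound (F0).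

2. Step 8. Esterification may stop short at the hindered O2, and prolonged heating may cause Z to E isomerization of the angelate. The fallback sets out from 12 and comes back at 13. The triol is esterified with 2-[bis(2,2,2-trifluoroethoxy)phosphoryl]propanoic acid (N,N'-diisopropylcarbodiimide, DMAP, CH2Cl2) to the tris[2-(bis(2,2,2-trifluoroethoxy)phosphoryl)propanoate] of 12 F1. The three Z-alkenes are then built on the ester by Still–Gennari olefination with acetaldehyde (KN(SiMe3)2, 18-crown-6, THF, −78 °C).

3. Step 4. Discrimination between O1 and O2 may be poor, the silyl group may migrate between them, or the diol may be silylated twice. The fallback sets out from 7 and comes back at 9. The diol is heated with Bu2SnO in toluene with removal of water to give the dibutylstannylene acetal of 7 F2. Its more accessible oxygen O1 is then silylated with the chlorosilyl ether 8 made from 6 as in step 4 (tin-acetal activation in place of direct silylation).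

**Further compounds**

F0 | step 5 | none | none
F1 | step 8 | tris[2-(bis(2,2,2-trifluoroethoxy)phosphoryl)propanoate] of 12 | C=C([C@H](CC=C(C)C)OC(=O)C(C)P(=O)(OCC(F)(F)F)OCC(F)(F)F)[C@H]1C[C@H]2O[C@@]2(C)[C@@H](OC(=O)C(C)P(=O)(OCC(F)(F)F)OCC(F)(F)F)[C@H]1OC(=O)C(C)P(=O)(OCC(F)(F)F)OCC(F)(F)F
F2 | step 4 | dibutylstannylene acetal of 7 | CC1=CC=C[C@@H]2O[Sn](CCCC)(CCCC)O[C@H]12
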